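**Retrosynthetic overview**

1. Numbering (germacrane): furanone O–C3=C2–C1(=O)–C10(C14H3); C4(C15H2OH)=C5; lactone O–C6–C7–C11(=C13H2)–C12(=O); C8 (ester carbon), C9H2.
2. 27 ⇐ 26 (C15–O desilylation) ⇐ 8α-alcohol 24 (Mitsunobu esterification, inversion at C8) ⇐ aldehyde 22 by forming C7–C8: intramolecular Nozaki–Hiyama allylation of C8H=O by the 3-(bromomethyl)butenolide (C13–Br, C11=C7). This closes the nine-membered ring O–C3–C4=C5–C6–C7–C8–C9–C10 last and creates C7, C8 and the C11=C13 exo-methylene under control of C6.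
3. Enabling feature: the γ-lactone ring (O–C6–C7–C11–C12) carries its exo-methylene C13 on C11 and the C8 carbinol on C7, so C13=C11–C7–C8–O is the homoallylic-alcohol retron of an SE2′ allylation, and the C7–C8 bond belongs to the nine-membered ring only.
4. 22 ⇐ butenolide by RCM (C7=C11) of a 2-(bromomethyl)acrylate ⇐ furanone by 5-endo-dig closure (O–C3) of hydroxy ynone 16 ⇐ Z-enyne 9 (C6 by CBS reduction, C4=C5 by directed hydroalumination–iodination) + Weinreb amide 15 from (S)-citramalic acid, whose C2, C1, C3, C4 and methyl map onto C10, C1, C9, C8 and C14.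
5. Ring order: furanone (step 11), butenolide (step 14), nine-membered oxacycle (step 16).

Key step: step 16

Remark: silyl ether 1 and (R)-2-methylbutanoic acid 25 are taken as purchasable (25 is otherwise accessible by Ru–BINAP hydrogenation of tiglic acid); the target's ester is (R)-configured as read from the SMILES.

**Route**

Step 1
Reactants: 1 tert-butyl(diphenyl)(prop-2-yn-1-yloxy)silane; 2 (E)-but-2-enoyl chloride
Product: 4 (E)-1-[(tert-butyldiphenylsilyl)oxy]hept-5-en-2-yn-4-one, via chloro{3-[(tert-butyldiphenylsilyl)oxy]prop-1-yn-1-yl}zinc 3 (not isolated)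
Conditions: n-BuLi, THF, −78 °C; ZnCl2, 0 °C; then 2, Pd(PPh3)4 (3 mol %), 0 °C → rt
Reagents that add atoms: zinc chloride, Cl[Zn]Cl (its atoms stay only in intermediate 3)
Why: Pd-catalysed acylation of an alkynylzinc (Negishi acylation) should give the cross-conjugated ynone by clean 1,2-union and avoids amine bases that would convert the acid chloride into a vinylketene.

Step 2
Reactants: 4 (E)-1-[(tert-butyldiphenylsilyl)oxy]hept-5-en-2-yn-4-one
Product: 5 (4S,5E)-1-[(tert-butyldiphenylsilyl)oxy]hept-5-en-2-yn-4-ol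
Conditions: (S)-Me-CBS (0.2 equiv), BH3·SMe2, THF, −30 °C; MeOH
Reagents that add atoms: none
Why: Corey–Bakshi–Shibata reduction in which the alkenyl group acts as the large and the linear alkynyl group as the small substituent, so the (S)-catalyst should deliver hydride to the Re face and set the future C6 centre (S at this stage).

Step 3
Reactants: 5 (4S,5E)-1-[(tert-butyldiphenylsilyl)oxy]hept-5-en-2-yn-4-ol
Product: 7 (2Z,4S,5E)-1-[(tert-butyldiphenylsilyl)oxy]-2-iodohepta-2,5-dien-4-ol, via cyclic sodium alkenyl(alkoxy)aluminate 6 (not isolated)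
Conditions: Red-Al, THF, 0 °C → rt; EtOAc; then I2, THF, −78 °C; aq. Rochelle salt/Na2S2O3
Reagents that add atoms: Red-Al, [Na+].COCCO[AlH2-]OCCOC (Al, Na and alkoxy groups in intermediate 6 only); iodine, II
Why: Alkoxide-directed trans-hydroalumination of the propargylic alcohol should place hydride on the proximal alkyne carbon (C5) and aluminium on C4 in a five-membered oxaluminole, and iodinolysis with retention gives the vinyl iodide with iodine cis to the carbinol, which fixes the C4=C5 geometry of the target.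

Step 4
Reactants: 7 (2Z,4S,5E)-1-[(tert-butyldiphenylsilyl)oxy]-2-iodohepta-2,5-dien-4-ol
Product: 8 (2Z,4S,5E)-1-[(tert-butyldiphenylsilyl)oxy]-2-iodo-4-[(triethylsilyl)oxy]hepta-2,5-diene
Conditions: TESCl, imidazole, DMF, 0 °C
Reagents that add atoms: chlorotriethylsilane, CC[Si](Cl)(CC)CC
Why: Standard silylation masks the Z-γ-hydroxy group, which would otherwise add to the enyne and ynone of steps 5–11 (furan formation) and would consume organolithium in step 10.

Step 5
Reactants: 8 (2Z,4S,5E)-1-[(tert-butyldiphenylsilyl)oxy]-2-iodo-4-[(triethylsilyl)oxy]hepta-2,5-diene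
Product: 9 (3E,5S,6E)-3-{[(tert-butyldiphenylsilyl)oxy]methyl}-5-[(triethylsilyl)oxy]octa-3,6-dien-1-yne (ethynyl group cis to the C5 carbinol carbon)
Conditions: HC≡CMgBr, ZnBr2, THF, 0 °C; then 8, Pd(PPh3)4 (5 mol %), rt
Reagents that add atoms: ethynylmagnesium bromide, C#C[Mg]Br
Why: Negishi coupling of the alkenyl iodide with ethynylzinc bromide should give the terminal enyne directly with retention of alkene geometry, supplying C2 and C3.

Step 6
Reactants: 10 (S)-citramalic acid [(2S)-2-hydroxy-2-methylbutanedioic acid]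
Product: 11 2-[(4S)-2,2,4-trimethyl-5-oxo-1,3-dioxolan-4-yl]acetic acid
Conditions: 2,2-dimethoxypropane, PPTS (cat.), rt
Reagents that add atoms: 2,2-dimethoxypropane, COC(C)(C)OC
Why: Acetonide formation selects the α-hydroxy acid (five-membered dioxolanone) and leaves the distal carboxyl free, which differentiates the two acid groups without touching the purchased C10 stereocentre.

Step 7
Reactants: 11 2-[(4S)-2,2,4-trimethyl-5-oxo-1,3-dioxolan-4-yl]acetic acid
Product: 12 (5S)-5-(2-hydroxyethyl)-2,2,5-trimethyl-1,3-dioxolan-4-one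
Conditions: BH3·THF, THF, 0 °C → rt; MeOH
Reagents that add atoms: none
Why: Borane reduces the free carboxylic acid much faster than the dioxolanone ester, as in the analogous malic acid series.

Step 8
Reactants: 12 (5S)-5-(2-hydroxyethyl)-2,2,5-trimethyl-1,3-dioxolan-4-one
Product: 14 methyl (2S)-2-hydroxy-4,4-dimethoxy-2-methylbutanoate, via 2-[(4S)-2,2,4-trimethyl-5-oxo-1,3-dioxolan-4-yl]acetaldehyde 13 (not isolated)
Conditions: Dess–Martin periodinane, NaHCO3, CH2Cl2, 0 °C → rt; filter, concentrate; then MeOH, HC(OMe)3, TsOH·H2O (cat.), 50 °C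
Reagents that add atoms: methanol, CO; trimethyl orthoformate, COC(OC)OC
Why: Dess–Martin oxidation followed by acid-catalysed acetalisation should mask the β-oxy aldehyde (future C8) at once, while acidic methanolysis opens the dioxolanone to the methyl ester.

Step 9
Reactants: 14 methyl (2S)-2-hydroxy-4,4-dimethoxy-2-methylbutanoate
Product: 15 (2S)-2-hydroxy-N,4,4-trimethoxy-N,2-dimethylbutanamide
Conditions: MeNH(OMe)·HCl, i-PrMgCl, THF, −20 → 0 °C
Reagents that add atoms: N,O-dimethylhydroxylamine hydrochloride, CNOC.Cl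
Why: Aminolysis of the ester with the chloromagnesium amide (Weinreb amide synthesis) is assisted by the neighbouring magnesium alkoxide and leaves the acetal untouched.

Step 10
Reactants: 9 (3E,5S,6E)-3-{[(tert-butyldiphenylsilyl)oxy]methyl}-5-[(triethylsilyl)oxy]octa-3,6-dien-1-yne; 15 (2S)-2-hydroxy-N,4,4-trimethoxy-N,2-dimethylbutanamide
Product: 16 (3S,7E,9S,10E)-7-{[(tert-butyldiphenylsilyl)oxy]methyl}-3-hydroxy-1,1-dimethoxy-3-methyl-9-[(triethylsilyl)oxy]dodeca-7,10-dien-5-yn-4-one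
Conditions: 9, n-BuLi, THF, −78 °C; then 15 (pre-treated with i-PrMgCl, 1.0 equiv), −78 → −20 °C; aq. NH4Cl
Reagents that add atoms: none
Why: Acylation of the lithium acetylide by the Weinreb amide stops at the ketone through the chelated tetrahedral intermediate and joins the two enantiopure fragments as the α′-hydroxy ynone.

Step 11
Reactants: 16 (3S,7E,9S,10E)-7-{[(tert-butyldiphenylsilyl)oxy]methyl}-3-hydroxy-1,1-dimethoxy-3-methyl-9-[(triethylsilyl)oxy]dodeca-7,10-dien-5-yn-4-one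
Product: 17 (2S)-5-{(2Z,4S,5E)-1-[(tert-butyldiphenylsilyl)oxy]-4-[(triethylsilyl)oxy]hepta-2,5-dien-2-yl}-2-(2,2-dimethoxyethyl)-2-methylfuran-3(2H)-one
Conditions: Ph3PAuNTf2 (3 mol %), 4 Å MS, CH2Cl2, 0 °C → rt
Reagents that add atoms: none
Why: Gold-catalysed 5-endo-dig addition of the free tertiary hydroxyl to the ynone β-carbon (C3) is an established cycloisomerisation of α′-hydroxy ynones to 3(2H)-furanones; the silyl ethers cannot compete and C10 is not involved.

Step 12
Reactants: 17 (2S)-5-{(2Z,4S,5E)-1-[(tert-butyldiphenylsilyl)oxy]-4-[(triethylsilyl)oxy]hepta-2,5-dien-2-yl}-2-(2,2-dimethoxyethyl)-2-methylfuran-3(2H)-one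
Product: 18 (2S)-5-{(2Z,4S,5E)-1-[(tert-butyldiphenylsilyl)oxy]-4-hydroxyhepta-2,5-dien-2-yl}-2-(2,2-dimethoxyethyl)-2-methylfuran-3(2H)-one
Conditions: HF·pyridine, pyridine, THF, 0 °C
Reagents that add atoms: none
Why: Buffered fluoride should cleave the secondary triethylsilyl ether far faster than the tert-butyldiphenylsilyl ether and leaves the acetal intact.

Step 13
Reactants: 18 (2S)-5-{(2Z,4S,5E)-1-[(tert-butyldiphenylsilyl)oxy]-4-hydroxyhepta-2,5-dien-2-yl}-2-(2,2-dimethoxyethyl)-2-methylfuran-3(2H)-one; 19 2-(bromomethyl)prop-2-enoic acid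
Product: 20 (2Z,4S,5E)-1-[(tert-butyldiphenylsilyl)oxy]-2-[(5S)-5-(2,2-dimethoxyethyl)-5-methyl-4-oxo-4,5-dihydrofuran-2-yl]hepta-2,5-dien-4-yl 2-(bromomethyl)prop-2-enoate
Conditions: DIC, DMAP (10 mol %), CH2Cl2, 0 °C
Reagents that add atoms: none
Why: Steglich esterification at low temperature with little DMAP acylates the C6 alcohol without substitution of the allylic bromide and brings in C11, C12 and C13.

Step 14
Reactants: 20 (2Z,4S,5E)-1-[(tert-butyldiphenylsilyl)oxy]-2-[(5S)-5-(2,2-dimethoxyethyl)-5-methyl-4-oxo-4,5-dihydrofuran-2-yl]hepta-2,5-dien-4-yl 2-(bromomethyl)prop-2-enoate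
Product: 21 (2S)-5-{(1Z)-1-[(2R)-4-(bromomethyl)-5-oxo-2,5-dihydrofuran-2-yl]-3-[(tert-butyldiphenylsilyl)oxy]prop-1-en-2-yl}-2-(2,2-dimethoxyethyl)-2-methylfuran-3(2H)-one
Conditions: Grubbs II (10 mol %), CH2Cl2 (5 mM), 40 °C
Reagents that add atoms: none
Why: Ring-closing metathesis between the propenyl group and the acrylate should form the butenolide C7=C11 bond with loss of propene; the trisubstituted, conjugated C2=C3 and C4=C5 alkenes are inert and the bromide appears only after all basic and Pd steps.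

Step 15
Reactants: 21 (2S)-5-{(1Z)-1-[(2R)-4-(bromomethyl)-5-oxo-2,5-dihydrofuran-2-yl]-3-[(tert-butyldiphenylsilyl)oxy]prop-1-en-2-yl}-2-(2,2-dimethoxyethyl)-2-methylfuran-3(2H)-one
Product: 22 2-[(2S)-5-{(1Z)-1-[(2R)-4-(bromomethyl)-5-oxo-2,5-dihydrofuran-2-yl]-3-[(tert-butyldiphenylsilyl)oxy]prop-1-en-2-yl}-2-methyl-3-oxo-2,3-dihydrofuran-2-yl]acetaldehyde
Conditions: TsOH·H2O (20 mol %), acetone/H2O 10:1, 0 °C → rt; used crude
Reagents that add atoms: water, O
Why: Mild acid hydrolysis of the dimethyl acetal unveils the C8 aldehyde under conditions that neither the allylic bromide, the butenolide nor the tert-butyldiphenylsilyl ether should feel, and avoids base that would trigger β-elimination across C9–C10.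

Step 16
Reactants: 22 2-[(2S)-5-{(1Z)-1-[(2R)-4-(bromomethyl)-5-oxo-2,5-dihydrofuran-2-yl]-3-[(tert-butyldiphenylsilyl)oxy]prop-1-en-2-yl}-2-methyl-3-oxo-2,3-dihydrofuran-2-yl]acetaldehyde
Product: 24 (2Z,4R,8R,9S,11S)-2-{[(tert-butyldiphenylsilyl)oxy]methyl}-9-hydroxy-11-methyl-7-methylidene-5,14-dioxatricyclo[9.2.1.0^4,8]tetradeca-1(13),2-diene-6,12-dione (germacrane 6R,7R,8S,10S; free 8α-OH), via allylchromium(III) dichloride 23 (not isolated)
Conditions: CrCl2 (8 equiv), THF, rt, syringe-pump addition of 22 (final 2 mM); aq. NH4Cl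
Reagents that add atoms: chromium(II) chloride, Cl[Cr]Cl (its atoms stay only in intermediate 23)
Why: Two equivalents of Cr(II) reduce the allylic C13–Br bond to the allylchromium(III) species 23, which adds through its γ-carbon C7 to the chromium-bound C8 aldehyde in a closed six-membered Zimmerman–Traxler array (SE2′ with allyl transposition), so that the butenolide becomes the α-methylene lactone as C7–C8 forms. The closest known reactions are intramolecular Nozaki–Hiyama allylations that close medium and large carbocycles and the Barbier additions of 3-(bromomethyl)furan-2(5H)-ones to aldehydes. The nine-membered ring O–C3–C4=C5–C6–C7–C8–C9–C10 closes in the 9-exo-trig mode at the aldehyde carbon and is the only ring formed. C7 is controlled by C6: the aldehyde should reach the butenolide face opposite the C6–C5 bond, because a cis-fused closure would force a nearly eclipsed C5–C6–C7–C8 torsion next to the Z-alkene, and this gives the trans-fused lactone (7R). C8 is controlled by the chair: the ring-fixed E-type allyl unit (C6 trans to CH2Cr) holds C6 pseudo-equatorial, and with the tether carbon C9 also pseudo-equatorial (anti to C11, H7 and H8 antiperiplanar) the 7,8-anti alcohol with the 8S (8α) configuration should result, which is the epimer that step 17 inverts. The step needs γ- over α-attack (the α-mode would require an eleven-membered ring and has no cyclic array), aldehyde over C1 ketone (a vinylogous ester carbonyl, inert to allylchromium) and cyclisation over oligomerisation (high dilution; the Z-C4=C5 bond and the planar furanone hold the chain ends close).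

Step 17
Reactants: 24 (2Z,4R,8R,9S,11S)-2-{[(tert-butyldiphenylsilyl)oxy]methyl}-9-hydroxy-11-methyl-7-methylidene-5,14-dioxatricyclo[9.2.1.0^4,8]tetradeca-1(13),2-diene-6,12-dione; 25 (R)-2-methylbutanoic acid
Product: 26 (2Z,4R,8R,9R,11S)-2-{[(tert-butyldiphenylsilyl)oxy]methyl}-11-methyl-7-methylidene-6,12-dioxo-5,14-dioxatricyclo[9.2.1.0^4,8]tetradeca-1(13),2-dien-9-yl (2R)-2-methylbutanoate
Conditions: PPh3, DIAD (betaine pre-formed at 0 °C), then 24 and 25, toluene, 0 °C → rt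
Reagents that add atoms: none
Why: Mitsunobu esterification, in which the carboxylate of 25 displaces the C8 alkoxyphosphonium by SN2 with inversion (8S → 8R), installs the ester and the natural 8β configuration at once without activating the acid, so its α-stereocentre is not at risk, while the C15 oxygen is still silylated.

Step 18
Reactants: 26 (2Z,4R,8R,9R,11S)-2-{[(tert-butyldiphenylsilyl)oxy]methyl}-11-methyl-7-methylidene-6,12-dioxo-5,14-dioxatricyclo[9.2.1.0^4,8]tetradeca-1(13),2-dien-9-yl (2R)-2-methylbutanoate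
Product: 27 (2Z,4R,8R,9R,11S)-2-(hydroxymethyl)-11-methyl-7-methylidene-6,12-dioxo-5,14-dioxatricyclo[9.2.1.0^4,8]tetradeca-1(13),2-dien-9-yl (2R)-2-methylbutanoate (CNP0307052.2)
Conditions: HF·pyridine, THF/pyridine, 0 °C → rt
Reagents that add atoms: none
Why: Fluoride-mediated cleavage of the primary allylic silyl ether under weakly acidic conditions should spare the ester, the α-methylene lactone and the furanone.

**Compound list**

1 | tert-butyl(diphenyl)(prop-2-yn-1-yloxy)silane | C#CCO[Si](c1ccccc1)(c1ccccc1)C(C)(C)C | starting material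
2 | (E)-but-2-enoyl chloride | C/C=C/C(Cl)=O | starting material
3 | chloro{3-[(tert-butyldiphenylsilyl)oxy]prop-1-yn-1-yl}zinc | Cl[Zn]C#CCO[Si](c1ccccc1)(c1ccccc1)C(C)(C)C | intermediate
4 | (E)-1-[(tert-butyldiphenylsilyl)oxy]hept-5-en-2-yn-4-one | C/C=C/C(=O)C#CCO[Si](c1ccccc1)(c1ccccc1)C(C)(C)C | intermediate
5 | (4S,5E)-1-[(tert-butyldiphenylsilyl)oxy]hept-5-en-2-yn-4-ol | O[C@@H](/C=C/C)C#CCO[Si](c1ccccc1)(c1ccccc1)C(C)(C)C | intermediate
6 | sodium (5S)-3-{[(tert-butyldiphenylsilyl)oxy]methyl}-2,2-bis(2-methoxyethoxy)-5-[(1E)-prop-1-en-1-yl]-2,5-dihydro-1,2-oxaluminol-2-uide (cyclic alkenyl(alkoxy)aluminate from 5; Al on C4, H on C5) | [Na+].COCCO[Al-]1(OCCOC)O[C@@H](/C=C/C)C=C1CO[Si](c2ccccc2)(c3ccccc3)C(C)(C)C | intermediate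
7 | (2Z,4S,5E)-1-[(tert-butyldiphenylsilyl)oxy]-2-iodohepta-2,5-dien-4-ol | O[C@@H](/C=C/C)/C=C(\I)CO[Si](c1ccccc1)(c1ccccc1)C(C)(C)C | intermediate
8 | (2Z,4S,5E)-1-[(tert-butyldiphenylsilyl)oxy]-2-iodo-4-[(triethylsilyl)oxy]hepta-2,5-diene | CC[Si](CC)(CC)O[C@@H](/C=C/C)/C=C(\I)CO[Si](c1ccccc1)(c1ccccc1)C(C)(C)C | intermediate
9 | (3E,5S,6E)-3-{[(tert-butyldiphenylsilyl)oxy]methyl}-5-[(triethylsilyl)oxy]octa-3,6-dien-1-yne | CC[Si](CC)(CC)O[C@@H](/C=C/C)/C=C(\C#C)CO[Si](c1ccccc1)(c1ccccc1)C(C)(C)C | intermediate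
10 | (S)-citramalic acid | OC(=O)[C@](C)(CC(=O)O)O | starting material
11 | 2-[(4S)-2,2,4-trimethyl-5-oxo-1,3-dioxolan-4-yl]acetic acid | O=C1OC(C)(C)O[C@@]1(C)CC(=O)O | intermediate
12 | (5S)-5-(2-hydroxyethyl)-2,2,5-trimethyl-1,3-dioxolan-4-one | O=C1OC(C)(C)O[C@@]1(C)CCO | intermediate
13 | 2-[(4S)-2,2,4-trimethyl-5-oxo-1,3-dioxolan-4-yl]acetaldehyde | O=C1OC(C)(C)O[C@@]1(C)CC=O | intermediate
14 | methyl (2S)-2-hydroxy-4,4-dimethoxy-2-methylbutanoate | COC(=O)[C@](C)(CC(OC)OC)O | intermediate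
15 | (2S)-2-hydroxy-N,4,4-trimethoxy-N,2-dimethylbutanamide | CON(C)C(=O)[C@](C)(CC(OC)OC)O | intermediate
16 | (3S,7E,9S,10E)-7-{[(tert-butyldiphenylsilyl)oxy]methyl}-3-hydroxy-1,1-dimethoxy-3-methyl-9-[(triethylsilyl)oxy]dodeca-7,10-dien-5-yn-4-one | CC[Si](CC)(CC)O[C@@H](/C=C/C)/C=C(\C#CC(=O)[C@](C)(CC(OC)OC)O)CO[Si](c1ccccc1)(c1ccccc1)C(C)(C)C | intermediate
17 | (2S)-5-{(2Z,4S,5E)-1-[(tert-butyldiphenylsilyl)oxy]-4-[(triethylsilyl)oxy]hepta-2,5-dien-2-yl}-2-(2,2-dimethoxyethyl)-2-methylfuran-3(2H)-one | CC[Si](CC)(CC)O[C@@H](/C=C/C)/C=C(/CO[Si](c1ccccc1)(c2ccccc2)C(C)(C)C)C3=CC(=O)[C@](C)(CC(OC)OC)O3 | intermediate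
18 | (2S)-5-{(2Z,4S,5E)-1-[(tert-butyldiphenylsilyl)oxy]-4-hydroxyhepta-2,5-dien-2-yl}-2-(2,2-dimethoxyethyl)-2-methylfuran-3(2H)-one | O[C@@H](/C=C/C)/C=C(/CO[Si](c1ccccc1)(c2ccccc2)C(C)(C)C)C3=CC(=O)[C@](C)(CC(OC)OC)O3 | intermediate
19 | 2-(bromomethyl)prop-2-enoic acid | C=C(CBr)C(=O)O | starting material
20 | (2Z,4S,5E)-1-[(tert-butyldiphenylsilyl)oxy]-2-[(5S)-5-(2,2-dimethoxyethyl)-5-methyl-4-oxo-4,5-dihydrofuran-2-yl]hepta-2,5-dien-4-yl 2-(bromomethyl)prop-2-enoate | C=C(CBr)C(=O)O[C@@H](/C=C/C)/C=C(/CO[Si](c1ccccc1)(c2ccccc2)C(C)(C)C)C3=CC(=O)[C@](C)(CC(OC)OC)O3 | intermediate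
21 | (2S)-5-{(1Z)-1-[(2R)-4-(bromomethyl)-5-oxo-2,5-dihydrofuran-2-yl]-3-[(tert-butyldiphenylsilyl)oxy]prop-1-en-2-yl}-2-(2,2-dimethoxyethyl)-2-methylfuran-3(2H)-one | O=C1O[C@@H](C=C1CBr)/C=C(/CO[Si](c2ccccc2)(c3ccccc3)C(C)(C)C)C4=CC(=O)[C@](C)(CC(OC)OC)O4 | intermediate
22 | 2-[(2S)-5-{(1Z)-1-[(2R)-4-(bromomethyl)-5-oxo-2,5-dihydrofuran-2-yl]-3-[(tert-butyldiphenylsilyl)oxy]prop-1-en-2-yl}-2-methyl-3-oxo-2,3-dihydrofuran-2-yl]acetaldehyde | O=C1O[C@@H](C=C1CBr)/C=C(/CO[Si](c2ccccc2)(c3ccccc3)C(C)(C)C)C4=CC(=O)[C@](C)(CC=O)O4 | intermediate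
23 | allylchromium(III) dichloride of 22 (CrCl2 on the butenolide 4-methylene carbon, C13) | O=C1O[C@@H](C=C1C[Cr](Cl)Cl)/C=C(/CO[Si](c2ccccc2)(c3ccccc3)C(C)(C)C)C4=CC(=O)[C@](C)(CC=O)O4 | intermediate
24 | (2Z,4R,8R,9S,11S)-2-{[(tert-butyldiphenylsilyl)oxy]methyl}-9-hydroxy-11-methyl-7-methylidene-5,14-dioxatricyclo[9.2.1.0^4,8]tetradeca-1(13),2-diene-6,12-dione | C=C1C(=O)O[C@@H]2/C=C(/CO[Si](c4ccccc4)(c5ccccc5)C(C)(C)C)C3=CC(=O)[C@](C)(C[C@H](O)[C@@H]12)O3 | intermediate
25 | (R)-2-methylbutanoic acid | CC[C@@H](C)C(=O)O | starting material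
26 | (2Z,4R,8R,9R,11S)-2-{[(tert-butyldiphenylsilyl)oxy]methyl}-11-methyl-7-methylidene-6,12-dioxo-5,14-dioxatricyclo[9.2.1.0^4,8]tetradeca-1(13),2-dien-9-yl (2R)-2-methylbutanoate | C=C1C(=O)O[C@@H]2/C=C(/CO[Si](c4ccccc4)(c5ccccc5)C(C)(C)C)C3=CC(=O)[C@](C)(C[C@@H](OC(=O)[C@H](C)CC)[C@@H]12)O3 | intermediate
27 | (2Z,4R,8R,9R,11S)-2-(hydroxymethyl)-11-methyl-7-methylidene-6,12-dioxo-5,14-dioxatricyclo[9.2.1.0^4,8]tetradeca-1(13),2-dien-9-yl (2R)-2-methylbutanoate | C=C1C(=O)O[C@@H]2/C=C(/CO)C3=CC(=O)[C@](C)(C[C@@H](OC(=O)[C@H](C)CC)[C@@H]12)O3 | target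

**Step count and risk**

Total steps: 18. Longest linear sequence: 14 (steps 1–5 and 10–18); the citramalic acid branch (steps 6–9) joins at step 10.

Steps most likely to fail:

1. Step 16 (key ring closure). The tethered aldehyde may close through the alternative chair with C9 pseudo-axial (or a boat arrangement), so that the C8 carbinol forms with the opposite configuration; some protonolysis of the allylchromium may accompany it. Fallback, setting out from 22 and returning at 26: the same closure would then deliver the 8β-alcohol (2Z,4R,8R,9R,11S)-2-{[(tert-butyldiphenylsilyl)oxy]methyl}-9-hydroxy-11-methyl-7-methylidene-5,14-dioxatricyclo[9.2.1.0^4,8]tetradeca-1(13),2-diene-6,12-dione F1. Instead of the inverting Mitsunobu reaction, F1 would be acylated with 25 with retention by Shiina mixed-anhydride esterification (2-methyl-6-nitrobenzoic anhydride, DMAP cat., Et3N, CH2Cl2, rt), which gives 26 directly.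

2. Step 14 (ring-closing metathesis). The allylic C–Br bond may degrade the ruthenium carbene, or closure onto the 1,1-disubstituted electron-poor acrylate may be too slow, so that cross-metathesis dimers and olefin isomerisation take over. Fallback, setting out from 18 and returning at 21: 18 would be esterified (DIC, DMAP) with the known 2-{[(tert-butyldimethylsilyl)oxy]methyl}prop-2-enoic acid to give the silyloxymethyl acrylate (2Z,4S,5E)-1-[(tert-butyldiphenylsilyl)oxy]-2-[(5S)-5-(2,2-dimethoxyethyl)-5-methyl-4-oxo-4,5-dihydrofuran-2-yl]hepta-2,5-dien-4-yl 2-{[(tert-butyldimethylsilyl)oxy]methyl}prop-2-enoate F2. Metathesis of this halide-free ester (Grubbs II) would give the 3-(silyloxymethyl)butenolide (2S)-5-{(1Z)-1-[(2R)-4-{[(tert-butyldimethylsilyl)oxy]methyl}-5-oxo-2,5-dihydrofuran-2-yl]-3-[(tert-butyldiphenylsilyl)oxy]prop-1-en-2-yl}-2-(2,2-dimethoxyethyl)-2-methylfuran-3(2H)-one F3. HF·pyridine at 0 °C (primary TBS far faster than TBDPS) would give the allylic alcohol (2S)-5-{(1Z)-3-[(tert-butyldiphenylsilyl)oxy]-1-[(2R)-4-(hydroxymethyl)-5-oxo-2,5-dihydrofuran-2-yl]prop-1-en-2-yl}-2-(2,2-dimethoxyethyl)-2-methylfuran-3(2H)-one F4, and CBr4/PPh3 would install the bromide after the ring is closed, giving 21.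

3. Step 17 (Mitsunobu inversion). Displacement at the hindered C8 carbinol, flanked by the ring-fusion carbon C7 and the neopentyl-type C9, may be outrun by elimination of the alkoxyphosphonium or may not proceed with the weakly acidic aliphatic acid. Fallback, setting out from 24 and returning at 26: the alcohol would first be converted with chloromethanesulfonyl chloride and pyridine (CH2Cl2, 0 °C) into the isolable sulfonate (2Z,4R,8S,9S,11S)-2-{[(tert-butyldiphenylsilyl)oxy]methyl}-11-methyl-7-methylidene-6,12-dioxo-5,14-dioxatricyclo[9.2.1.0^4,8]tetradeca-1(13),2-dien-9-yl chloromethanesulfonate F5. This would then be displaced with inversion by caesium (R)-2-methylbutanoate (from 25 and Cs2CO3) with 18-crown-6 in toluene at 60 °C, a sulfonate/caesium carboxylate SN2 sequence used for hindered secondary alcohols, giving 26.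

Further compounds
F1 | step 16 | (2Z,4R,8R,9R,11S)-2-{[(tert-butyldiphenylsilyl)oxy]methyl}-9-hydroxy-11-methyl-7-methylidene-5,14-dioxatricyclo[9.2.1.0^4,8]tetradeca-1(13),2-diene-6,12-dione | C=C1C(=O)O[C@@H]2/C=C(/CO[Si](c4ccccc4)(c5ccccc5)C(C)(C)C)C3=CC(=O)[C@](C)(C[C@@H](O)[C@@H]12)O3
F2 | step 14 | (2Z,4S,5E)-1-[(tert-butyldiphenylsilyl)oxy]-2-[(5S)-5-(2,2-dimethoxyethyl)-5-methyl-4-oxo-4,5-dihydrofuran-2-yl]hepta-2,5-dien-4-yl 2-{[(tert-butyldimethylsilyl)oxy]methyl}prop-2-enoate | C=C(CO[Si](C)(C)C(C)(C)C)C(=O)O[C@@H](/C=C/C)/C=C(/CO[Si](c1ccccc1)(c2ccccc2)C(C)(C)C)C3=CC(=O)[C@](C)(CC(OC)OC)O3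
F3 | step 14 | (2S)-5-{(1Z)-1-[(2R)-4-{[(tert-butyldimethylsilyl)oxy]methyl}-5-oxo-2,5-dihydrofuran-2-yl]-3-[(tert-butyldiphenylsilyl)oxy]prop-1-en-2-yl}-2-(2,2-dimethoxyethyl)-2-methylfuran-3(2H)-one | O=C1O[C@@H](C=C1CO[Si](C)(C)C(C)(C)C)/C=C(/CO[Si](c2ccccc2)(c3ccccc3)C(C)(C)C)C4=CC(=O)[C@](C)(CC(OC)OC)O4
F4 | step 14 | (2S)-5-{(1Z)-3-[(tert-butyldiphenylsilyl)oxy]-1-[(2R)-4-(hydroxymethyl)-5-oxo-2,5-dihydrofuran-2-yl]prop-1-en-2-yl}-2-(2,2-dimethoxyethyl)-2-methylfuran-3(2H)-one | O=C1O[C@@H](C=C1CO)/C=C(/CO[Si](c2ccccc2)(c3ccccc3)C(C)(C)C)C4=CC(=O)[C@](C)(CC(OC)OC)O4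
F5 | step 17 | (2Z,4R,8S,9S,11S)-2-{[(tert-butyldiphenylsilyl)oxy]methyl}-11-methyl-7-methylidene-6,12-dioxo-5,14-dioxatricyclo[9.2.1.0^4,8]tetradeca-1(13),2-dien-9-yl chloromethanesulfonate | C=C1C(=O)O[C@@H]2/C=C(/CO[Si](c4ccccc4)(c5ccccc5)C(C)(C)C)C3=CC(=O)[C@](C)(C[C@H](OS(=O)(=O)CCl)[C@@H]12)O3
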